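**Retrosynthetic overview**
- The target comes from its hexabenzyl ether by global hydrogenolysis in the last step.
- The dihydroflavonol ring C is closed last, on the finished biaryl: a 2′-hydroxychalcone undergoes catalyst-controlled 6-endo oxa-Michael closure to the (2S)-flavanone (chalcone isomerase logic), then C3 hydroxylation anti to the aryl group (flavanone 3-hydroxylase logic), in one operation.
- That chalcone comes from a biaryl methyl ketone and 4-(benzyloxy)benzaldehyde by Claisen–Schmidt condensation.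
- The biaryl ketone comes from a 3′-bromoflavone and a 3-iodo-2-hydroxyacetophenone by one-pot borylation/Suzuki coupling, so the biaryl bond joins a flavone to a simple acetophenone, not two finished flavonoids.
- The flavone ring C is formed first, from a chalcone by oxa-Michael closure and dehydrogenation (flavone synthase logic); both chalcones use the same dibenzylated phloroacetophenone.

**Assumptions**
- The biaryl axis (three small ortho substituents) rotates freely at room temperature, so only C2 and C3 need control.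
- 4-(Benzyloxy)-3-bromobenzaldehyde and 4-(benzyloxy)benzaldehyde are bought as catalogue compounds.
- The thiourea pseudoenantiomer that furnishes the 2S flavanone is the one used; a model chalcone is run first to establish the sense of induction.

**Route**

Step 1
Reactants: 1 phloroacetophenone (1-(2,4,6-trihydroxyphenyl)ethanone)
Product: 2 acetophenone 1-[2,4-bis(benzyloxy)-6-hydroxyphenyl]ethanone
Conditions: BnBr (2.1 equiv), K2CO3 (2.2 equiv), DMF, 0 °C to rt, 12 h
Reagents that add atoms: benzyl bromide, BrCc1ccccc1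
Why: Williamson ether synthesis in which two hydroxyls are alkylated while the remaining ortho hydroxyl is hydrogen-bonded to the ketone and too unreactive for K2CO3/BnBr; no stereocentre is formed.

Step 2
Reactants: 2 acetophenone 1-[2,4-bis(benzyloxy)-6-hydroxyphenyl]ethanone; 3 aldehyde 4-(benzyloxy)-3-bromobenzaldehyde
Product: 4 chalcone (E)-1-[2,4-bis(benzyloxy)-6-hydroxyphenyl]-3-[4-(benzyloxy)-3-bromophenyl]prop-2-en-1-one
Conditions: KOH (50% aq, excess), EtOH–THF, rt, 48 h; then cold 1 M HCl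
Reagents that add atoms: none
Why: Claisen–Schmidt condensation (aldol addition then E1cB dehydration) gives the E-enone under thermodynamic control; no stereocentre is formed.

Step 3
Reactants: 4 chalcone (E)-1-[2,4-bis(benzyloxy)-6-hydroxyphenyl]-3-[4-(benzyloxy)-3-bromophenyl]prop-2-en-1-one
Product: 6 bromoflavone 5,7-bis(benzyloxy)-2-[4-(benzyloxy)-3-bromophenyl]-4H-chromen-4-one, via racemic flavanone 5 (not isolated)
Conditions: I2 (10 mol %), DMSO, 130 °C, 3 h; Na2S2O3 work-up
Reagents that add atoms: none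
Why: Iodine-catalysed oxidative cyclisation in which 6-endo oxa-Michael closure of ring C gives the flavanone, and α-iodination/HI elimination with DMSO as terminal oxidant then gives the flavone, so no stereocentre survives.

Step 4
Reactants: 2 acetophenone 1-[2,4-bis(benzyloxy)-6-hydroxyphenyl]ethanone
Product: 7 iodoketone 1-[4,6-bis(benzyloxy)-2-hydroxy-3-iodophenyl]ethanone
Conditions: BnNMe3·ICl2 (1.05 equiv), NaHCO3 (3 equiv), CH2Cl2–MeOH, rt, 3 h
Reagents that add atoms: benzyltrimethylammonium dichloroiodate, C[N+](C)(C)Cc1ccccc1.Cl[I-]Cl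
Why: Electrophilic aromatic iodination goes ortho to the chelated phenol, because position 3 (between OH and OBn) is less hindered than position 5 (between two benzyloxy groups), as known for 2-hydroxy-4,6-dialkoxyacetophenones; no stereocentre is formed.

Step 5
Reactants: 6 bromoflavone 5,7-bis(benzyloxy)-2-[4-(benzyloxy)-3-bromophenyl]-4H-chromen-4-one; 7 iodoketone 1-[4,6-bis(benzyloxy)-2-hydroxy-3-iodophenyl]ethanone
Product: 9 biaryl ketone 2-{3-[3-acetyl-4,6-bis(benzyloxy)-2-hydroxyphenyl]-4-(benzyloxy)phenyl}-5,7-bis(benzyloxy)-4H-chromen-4-one, via pinacol boronate 8 (not isolated)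
Conditions: 6, bis(pinacolato)diboron (1.1 equiv), Pd(dppf)Cl2 (5 mol %), KOAc (3 equiv), 1,4-dioxane, 90 °C, 6 h; then 7 (1.0 equiv), Pd(OAc)2 (5 mol %), 2-dicyclohexylphosphino-2′,6′-dimethoxybiphenyl (10 mol %), aq K3PO4 (4 equiv), 90 °C, 12 h
Reagents that add atoms: none
Why: One-pot Miyaura borylation then Suzuki–Miyaura coupling, in which zerovalent palladium inserts into the C–I bond of 7 and the bulky electron-rich biaryl phosphine tolerates the two ortho substituents and the phenoxide; the new axis is not a stable stereo element.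

Step 6
Reactants: 9 biaryl ketone 2-{3-[3-acetyl-4,6-bis(benzyloxy)-2-hydroxyphenyl]-4-(benzyloxy)phenyl}-5,7-bis(benzyloxy)-4H-chromen-4-one; 10 aldehyde 4-(benzyloxy)benzaldehyde
Product: 11 chalcone (E)-1-[4,6-bis(benzyloxy)-3-{2-(benzyloxy)-5-[5,7-bis(benzyloxy)-4-oxo-4H-chromen-2-yl]phenyl}-2-hydroxyphenyl]-3-[4-(benzyloxy)phenyl]prop-2-en-1-one
Conditions: KOH (50% aq, 15 equiv), EtOH–THF (1:1), rt, 48–72 h, Ar; then cold 1 M HCl to pH 3
Reagents that add atoms: none
Why: Claisen–Schmidt condensation at the only enolisable position (the flavone has none and tolerates cold alkali) gives the E-enone; no stereocentre is formed.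

Step 7
Reactants: 11 chalcone (E)-1-[4,6-bis(benzyloxy)-3-{2-(benzyloxy)-5-[5,7-bis(benzyloxy)-4-oxo-4H-chromen-2-yl]phenyl}-2-hydroxyphenyl]-3-[4-(benzyloxy)phenyl]prop-2-en-1-one
Product: 15 dihydroflavonol (2R,3R)-5,7-bis(benzyloxy)-8-{2-(benzyloxy)-5-[5,7-bis(benzyloxy)-4-oxo-4H-chromen-2-yl]phenyl}-2-[4-(benzyloxy)phenyl]-3-hydroxy-2,3-dihydro-4H-chromen-4-one, via (2S)-flavanone 12 (not isolated), via silyl enol ether 13 (not isolated), via silyloxy epoxide 14 (not isolated)
Conditions: 9-epi-quinine- or 9-epi-quinidine-derived N-[3,5-bis(trifluoromethyl)phenyl]thiourea (10 mol %, the pseudoenantiomer chosen for (2S)-12), PhMe, 30 °C, 72 h; cold 0.5 M HCl wash; Me3SiOTf (3 equiv), Et3N (4 equiv), CH2Cl2, −78 to 0 °C; cold NaHCO3 wash; dimethyldioxirane (1.2 equiv), acetone–CH2Cl2, −40 °C; citric acid, MeOH–THF, 0 °C to rt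
Reagents that add atoms: dimethyldioxirane, CC1(C)OO1
Why: Proposed new method: the quinuclidine nitrogen deprotonates the chelated 2′-phenol while the thiourea hydrogen-bonds the enone carbonyl, so the phenoxide adds 6-endo to one enantioface of the β-carbon and sets C2 as S (the 6′-benzyloxy group twists the enone and drives the equilibrium to the flavanone), soft enolisation with Me3SiOTf/Et3N then gives the enol ether without a free enolate that could ring-open and racemise, and dimethyldioxirane epoxidises the enol ether on the face away from the C2 aryl group so that hydrolysis leaves the 3-hydroxyl trans to the aryl (3R, while 2S becomes 2R only through the priority change); the closest known reaction types are the cinchona-thiourea-catalysed intramolecular oxa-Michael addition of simple 2′-hydroxychalcones and the Rubottom oxidation of flavanone silyl enol ethers, here telescoped and applied to a 3′-aryl-6′-alkoxychalcone for the first time.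

Step 8
Reactants: 15 dihydroflavonol (2R,3R)-5,7-bis(benzyloxy)-8-{2-(benzyloxy)-5-[5,7-bis(benzyloxy)-4-oxo-4H-chromen-2-yl]phenyl}-2-[4-(benzyloxy)phenyl]-3-hydroxy-2,3-dihydro-4H-chromen-4-one
Product: 16 target (2R,3R)-3,5,7-trihydroxy-8-[2-hydroxy-5-(5,7-dihydroxy-4-oxo-4H-chromen-2-yl)phenyl]-2-(4-hydroxyphenyl)-2,3-dihydro-4H-chromen-4-one
Conditions: H2 (1 atm), palladium on carbon (10 wt % Pd), THF–MeOH (1:1), rt, 4–8 h, monitored; filtration under Ar
Reagents that add atoms: none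
Why: Hydrogenolysis of the six benzyl ethers under neutral conditions at room temperature leaves the flavone double bond, the C2–O bond and both stereocentres untouched.

**Compound list**
1 | 1-(2,4,6-trihydroxyphenyl)ethanone | CC(=O)c1c(O)cc(O)cc1O | starting material
2 | 1-[2,4-bis(benzyloxy)-6-hydroxyphenyl]ethanone | CC(=O)c1c(O)cc(OCc2ccccc2)cc1OCc1ccccc1 | intermediate
3 | 4-(benzyloxy)-3-bromobenzaldehyde | O=Cc1ccc(OCc2ccccc2)c(Br)c1 | starting material
4 | (E)-1-[2,4-bis(benzyloxy)-6-hydroxyphenyl]-3-[4-(benzyloxy)-3-bromophenyl]prop-2-en-1-one | O=C(/C=C/c1ccc(OCc2ccccc2)c(Br)c1)c1c(O)cc(OCc2ccccc2)cc1OCc1ccccc1 | intermediate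
5 | racemic 5,7-bis(benzyloxy)-2-[4-(benzyloxy)-3-bromophenyl]-2,3-dihydro-4H-chromen-4-one | O=C1CC(c2ccc(OCc3ccccc3)c(Br)c2)Oc2cc(OCc3ccccc3)cc(OCc3ccccc3)c21 | intermediate
6 | 5,7-bis(benzyloxy)-2-[4-(benzyloxy)-3-bromophenyl]-4H-chromen-4-one | O=c1cc(-c2ccc(OCc3ccccc3)c(Br)c2)oc2cc(OCc3ccccc3)cc(OCc3ccccc3)c12 | intermediate
7 | 1-[4,6-bis(benzyloxy)-2-hydroxy-3-iodophenyl]ethanone | CC(=O)c1c(O)c(I)c(OCc2ccccc2)cc1OCc1ccccc1 | intermediate
8 | 5,7-bis(benzyloxy)-2-[4-(benzyloxy)-3-(4,4,5,5-tetramethyl-1,3,2-dioxaborolan-2-yl)phenyl]-4H-chromen-4-one | O=c1cc(-c2ccc(OCc3ccccc3)c(B3OC(C)(C)C(C)(C)O3)c2)oc2cc(OCc3ccccc3)cc(OCc3ccccc3)c12 | intermediate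
9 | 2-{3-[3-acetyl-4,6-bis(benzyloxy)-2-hydroxyphenyl]-4-(benzyloxy)phenyl}-5,7-bis(benzyloxy)-4H-chromen-4-one | CC(=O)c1c(O)c(-c2cc(-c3cc(=O)c4c(OCc5ccccc5)cc(OCc5ccccc5)cc4o3)ccc2OCc2ccccc2)c(OCc2ccccc2)cc1OCc1ccccc1 | intermediate
10 | 4-(benzyloxy)benzaldehyde | O=Cc1ccc(OCc2ccccc2)cc1 | starting material
11 | (E)-1-[4,6-bis(benzyloxy)-3-{2-(benzyloxy)-5-[5,7-bis(benzyloxy)-4-oxo-4H-chromen-2-yl]phenyl}-2-hydroxyphenyl]-3-[4-(benzyloxy)phenyl]prop-2-en-1-one | O=C(/C=C/c1ccc(OCc2ccccc2)cc1)c1c(O)c(-c2cc(-c3cc(=O)c4c(OCc5ccccc5)cc(OCc5ccccc5)cc4o3)ccc2OCc2ccccc2)c(OCc2ccccc2)cc1OCc1ccccc1 | intermediate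
12 | (2S)-5,7-bis(benzyloxy)-8-{2-(benzyloxy)-5-[5,7-bis(benzyloxy)-4-oxo-4H-chromen-2-yl]phenyl}-2-[4-(benzyloxy)phenyl]-2,3-dihydro-4H-chromen-4-one | O=C1c2c(OCc3ccccc3)cc(OCc3ccccc3)c(-c3cc(-c4cc(=O)c5c(OCc6ccccc6)cc(OCc6ccccc6)cc5o4)ccc3OCc3ccccc3)c2O[C@H](c2ccc(OCc3ccccc3)cc2)C1 | intermediate
13 | trimethylsilyl enol ether of 12: 2-{4-(benzyloxy)-3-[(2S)-5,7-bis(benzyloxy)-2-[4-(benzyloxy)phenyl]-4-(trimethylsilyloxy)-2H-chromen-8-yl]phenyl}-5,7-bis(benzyloxy)-4H-chromen-4-one | C[Si](C)(C)OC1=C[C@@H](c2ccc(OCc3ccccc3)cc2)Oc2c(-c3cc(-c4cc(=O)c5c(OCc6ccccc6)cc(OCc6ccccc6)cc5o4)ccc3OCc3ccccc3)c(OCc3ccccc3)cc(OCc3ccccc3)c12 | intermediate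
14 | silyloxy epoxide of 13: 3,4-epoxy-4-(trimethylsilyloxy) derivative, epoxide oxygen anti to the C2 aryl group, (2R,3R,4R) in chroman numbering | C[Si](C)(C)O[C@]12c3c(OCc4ccccc4)cc(OCc4ccccc4)c(-c4cc(-c5cc(=O)c6c(OCc7ccccc7)cc(OCc7ccccc7)cc6o5)ccc4OCc4ccccc4)c3O[C@H](c3ccc(OCc4ccccc4)cc3)[C@H]1O2 | intermediate
15 | (2R,3R)-5,7-bis(benzyloxy)-8-{2-(benzyloxy)-5-[5,7-bis(benzyloxy)-4-oxo-4H-chromen-2-yl]phenyl}-2-[4-(benzyloxy)phenyl]-3-hydroxy-2,3-dihydro-4H-chromen-4-one | O=C1c2c(OCc3ccccc3)cc(OCc3ccccc3)c(-c3cc(-c4cc(=O)c5c(OCc6ccccc6)cc(OCc6ccccc6)cc5o4)ccc3OCc3ccccc3)c2O[C@H](c2ccc(OCc3ccccc3)cc2)[C@H]1O | intermediate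
16 | (2R,3R)-3,5,7-trihydroxy-8-[2-hydroxy-5-(5,7-dihydroxy-4-oxo-4H-chromen-2-yl)phenyl]-2-(4-hydroxyphenyl)-2,3-dihydro-4H-chromen-4-one | O=C1c2c(O)cc(O)c(-c3cc(-c4cc(=O)c5c(O)cc(O)cc5o4)ccc3O)c2O[C@H](c2ccc(O)cc2)[C@H]1O | target

**Step count and risks**

Total steps: 8. Longest linear sequence: 7 (steps 1, 2, 3, 5, 6, 7, 8); step 4 is a one-step branch from 2.

The three steps most likely to fail:

Step 7 (cyclisation/hydroxylation). The catalyst may give low conversion or low enantiomeric excess on this hindered 3′-aryl chalcone, and the enantiomeric excess cannot be upgraded before hydroxylation. It is checked on an aliquot of 12 by chiral HPLC, and 15 is recrystallised. The fallback sets out from 11 and comes back at 15, and closes the ring by epoxide opening instead of oxa-Michael addition. The chelated phenol of 11 is alkylated (NaH, MOMCl, DMF, 0 °C) to the 2′-O-methoxymethyl chalcone F1. Juliá–Colonna epoxidation (poly-L-leucine, urea–H2O2, DBU, THF, rt) gives the (2R,3S)-epoxy ketone F2. HCl in MeOH–THF at 45 °C removes the methoxymethyl group, and the freed phenol opens the epoxide 6-endo at the benzylic carbon with inversion, giving the 2,3-trans (2R,3R) compound 15 directly. The known weakness is partial loss of enantiomeric purity through carbocation character at the 4-benzyloxybenzylic carbon.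

Step 5 (one-pot borylation/Suzuki coupling). The iodide 7 is electron-rich, flanked by two ortho substituents, and present as a phenoxide, so oxidative addition may be slow and protodeiodination may win. The fallback sets out from 7 and comes back at 9, and masks the phenol. Compound 7 is converted (NaH, MOMCl, DMF) to the methoxymethyl ether F3. F3 is coupled with boronate 8 (made from 6 as in step 5 and filtered through silica) under the same Pd(OAc)2/biaryl phosphine conditions to give the protected biaryl ketone F4. Brief HCl in MeOH–THF at 40 °C removes the methoxymethyl group ortho to the ketone and gives 9.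

Step 8 (global hydrogenolysis). Six benzyl ethers must go without reducing the flavone C2=C3 bond or cleaving the benzylic C2–O bond of the dihydroflavonol, and the free 4′-phenol product can epimerise at C2 if heated or made basic. The fallback sets out from 15 and comes back at 16, and replaces reduction by Lewis-acid dealkylation: BCl3 (excess) with pentamethylbenzene as benzyl-cation scavenger, CH2Cl2, −78 °C, then MeOH quench. This fallback makes no new compound (F0).

Further compounds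
F1 | step 7 | (E)-1-[4,6-bis(benzyloxy)-3-{2-(benzyloxy)-5-[5,7-bis(benzyloxy)-4-oxo-4H-chromen-2-yl]phenyl}-2-(methoxymethoxy)phenyl]-3-[4-(benzyloxy)phenyl]prop-2-en-1-one | O=C(/C=C/c1ccc(OCc2ccccc2)cc1)c1c(OCOC)c(-c2cc(-c3cc(=O)c4c(OCc5ccccc5)cc(OCc5ccccc5)cc4o3)ccc2OCc2ccccc2)c(OCc2ccccc2)cc1OCc1ccccc1
F2 | step 7 | {4,6-bis(benzyloxy)-3-{2-(benzyloxy)-5-[5,7-bis(benzyloxy)-4-oxo-4H-chromen-2-yl]phenyl}-2-(methoxymethoxy)phenyl}{(2R,3S)-3-[4-(benzyloxy)phenyl]oxiran-2-yl}methanone | O=C([C@@H]1O[C@H]1c1ccc(OCc2ccccc2)cc1)c1c(OCOC)c(-c2cc(-c3cc(=O)c4c(OCc5ccccc5)cc(OCc5ccccc5)cc4o3)ccc2OCc2ccccc2)c(OCc2ccccc2)cc1OCc1ccccc1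
F3 | step 5 | 1-[4,6-bis(benzyloxy)-3-iodo-2-(methoxymethoxy)phenyl]ethanone | CC(=O)c1c(OCOC)c(I)c(OCc2ccccc2)cc1OCc1ccccc1
F4 | step 5 | 2-{3-[3-acetyl-4,6-bis(benzyloxy)-2-(methoxymethoxy)phenyl]-4-(benzyloxy)phenyl}-5,7-bis(benzyloxy)-4H-chromen-4-one | CC(=O)c1c(OCOC)c(-c2cc(-c3cc(=O)c4c(OCc5ccccc5)cc(OCc5ccccc5)cc4o3)ccc2OCc2ccccc2)c(OCc2ccccc2)cc1OCc1ccccc1
F0 | step 8 | none | none
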